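(The earlier runs and the new flask are simulated on assumed constants, noise included.)

Sunday's flask, whose charge alpha repeats, ended with 78.8% target and 16.2% isomer of the product after 40.0 h. You now take over alpha, beta and delta.

| flask | substrate | capture agent | remark | time |
|---|---|---|---|---|
| Sunday's | 0.25 M | 5 mM | run made earlier |  |
| Tuesday's | 0.35 M | 5 mM | run made earlier |  |
| Wednesday's | 0.55 M | 5 mM | run made earlier |  |
| delta | 0.25 M | 5.00 mM | a single well-mixed tank run continuously and read at steady state, 40 h in it on average |  |
| beta | 0.25 M (fed, over 32.0 h) | 5.00 mM | all but substrate at the start; substrate goes in evenly over 32.0 h, the run ends at 40 h | 40 h |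
| alpha | 0.25 M | 5.00 mM | everything together in a closed stirred flask, run for 40 h | 40 h |

| run | time / h | target / % | isomer of the product / % |
|---|---|---|---|
| Sunday's | 3.00 | 78.2 | 8.6 |
| Sunday's | 6.00 | 80.6 | 11.9 |
| Sunday's | 12.0 | 80.5 | 14.1 |
| Sunday's | 20.0 | 80.3 | 15.5 |
| Sunday's | 40.0 | 78.8 | 16.2 |
| Tuesday's | 2.50 | 75.2 | 8.8 |
| Tuesday's | 5.00 | 80.5 | 11.9 |
| Tuesday's | 10.0 | 81.7 | 16.0 |
| Tuesday's | 15.0 | 80.3 | 15.7 |
| Tuesday's | 30.0 | 80.2 | 13.3 |
| Wednesday's | 6.00 | 81.9 | 12.5 |
| Wednesday's | 12.0 | 80.6 | 14.9 |
| Wednesday's | 20.0 | 78.7 | 15.9 |
| Wednesday's | 25.0 | 79.7 | 15.1 |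
| Wednesday's | 30.0 | 79.0 | 14.9 |

(standard deviation of a reading: 1 percentage point)

- the stated concentrations are those of everything mixed, before any reaction; amounts are the same in each set-up
- the feed brings no volume worth counting
- the earlier runs were made in a closed, stirred flask

1. the set-up with the highest share of target in all that became target or isomer of the product or trapped intermediate, at the outlet or at the end ("none" if the first two lie within 2 percentage points) (delta / beta / alpha / none)
2. share of target in all that became target or isomer of the product or trapped intermediate, at the outlet or at the end, delta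
3. share of target in all that became target or isomer of the product or trapped intermediate, at the outlet or at the end, beta
4. share of target in all that became target or isomer of the product or trapped intermediate, at the outlet or at the end, alpha

I followed one molecule of product. Over the last readings of Sunday's, Tuesday's and Wednesday's runs, isomer over target averaged 0.187, at charges from 0.25 M to 0.55 M. So I treated the two as one pool under thermodynamic control. I carried the pool share, the chance that a molecule in that pool stands as target: 84.3%.

At [capture agent] = 5.00 mM, the agent can take at most 2.00% of the substrate charge in alpha. Even then, alpha's share would be 82.5%, so expect it between that and the pool share.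

Don't take an early reading for the end. Sunday's ratio at 3.00 h was 0.110, lower than the late average. Delta holds young molecules beside old ones, so I expected it slightly above beta, but by less than 2 percentage points. My answer was none.

The forecast gave 83.2% for delta, 82.2% for beta and 81.6% for alpha, and its answer was none: “Delta leads beta by only about 1 point, inside the 2-point limit”. Its alpha lay below my range.

Delta gave 84.7%, beta 84.0% and alpha 83.9%, so the answer was none.

    substrate ⇌ intermediate A (K = 2.70, k = 0.0280 h⁻¹)
    intermediate A → intermediate B (k = 0.0240 h⁻¹)
    substrate → target (k = 0.770 h⁻¹)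
    intermediate B ⇌ target (K = 4.00, k = 0.00300 h⁻¹)
    substrate → intermediate B (k = 0.00390 h⁻¹)
    intermediate A → decomposed reagent (k = 0.0350 h⁻¹)
    target ⇌ isomer of the product (K = 0.190, k = 0.0820 h⁻¹)
    capture agent + intermediate A → trapped intermediate (k = 0.390 M⁻¹ h⁻¹)

In alpha, target and isomer of the product relax into each other with a half-life of 1.35 h, far shorter than the run's 40 h. Beside the pool share of 84.3%, alpha read earlier, at 25 h, gave 84.0%.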